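## Retrosynthetic overview

1. Target 29 comes from diol 28 by double allylic oxidation, and 28 from cycloadduct 25 (formyl → CH2OAc); both acetates are in place before the final steps.
2. The pyran and the seven-membered ring close together (C4–C4a, C4a–C9a, O2–C1) in a domino Knoevenagel / intramolecular inverse-demand oxa-Diels–Alder reaction of aldehyde 22 with malondialdehyde.
3. Aldehyde 22 comes from the C7–C8 bond, made by a nickel/chromium-catalysed Nozaki–Hiyama–Kishi coupling of fragment 1 (cyclopropane aldehyde 9) with fragment 2 (iododienyl acetate 19).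
4. Fragment 1: prenol + diketene, Rh-catalysed enantioselective intramolecular cyclopropanation. Fragment 2: propargyl alcohol, ethynyltrimethylsilane and acetic acid via Pd silylstannation, Sonogashira coupling and Ru-catalysed hydro-acetoxylation.
5. Ring order: cyclopropane first (step 4), then pyran and seven-membered ring in one step (step 17).

Locants used below (cyclohepta[c]pyran numbering): C1 acetal carbon, O2, C3=C4, C4a, C5 and C6 bridged by CMe2, C7, C8=C9, C9a; C14 is the carbon on C9.

Assumption: the carbinol centre C7 made in the fragment coupling is carried as an epimer mixture (it becomes the ketone in the last step) and is left undefined in names and SMILES.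

## Route

**Fragment 1 (steps 1–7)**

Step 1
Reactants: 1 3-methylbut-2-en-1-ol; 2 diketene
Product: 3 3-methylbut-2-en-1-yl 3-oxobutanoate
Conditions: NaOAc (cat.), THF, reflux
Reagents that add atoms: none
Why: Acetoacetylation of the primary allylic alcohol by ring opening of diketene (acyl transfer); no stereocenter.

Step 2
Reactants: 3 3-methylbut-2-en-1-yl 3-oxobutanoate
Product: 4 3-methylbut-2-en-1-yl 2-diazo-3-oxobutanoate
Conditions: MsN3, Et3N, MeCN, 0 °C to rt
Reagents that add atoms: methanesulfonyl azide, CS(=O)(=O)N=[N+]=[N-]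
Why: Regitz diazo transfer to the doubly activated methylene.

Step 3
Reactants: 4 3-methylbut-2-en-1-yl 2-diazo-3-oxobutanoate
Product: 5 3-methylbut-2-en-1-yl diazoacetate
Conditions: LiOH, H2O/MeCN, rt
Reagents that add atoms: none
Why: Hydroxide-induced deacetylation (retro-Claisen cleavage) of the 2-diazo-1,3-dicarbonyl leaves the diazoacetate.

Step 4
Reactants: 5 3-methylbut-2-en-1-yl diazoacetate
Product: 6 (1S,5R)-6,6-dimethyl-3-oxabicyclo[3.1.0]hexan-2-one
Conditions: Rh2(5S-MEPY)4 (1 mol %), CH2Cl2, reflux, slow addition of 5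
Reagents that add atoms: none
Why: Doyle enantioselective intramolecular cyclopropanation of an allylic diazoacetate; the chiral dirhodium carboxamidate selects the alkene face and sets both cyclopropane stereocenters (the lactone enforces the cis relationship), with literature ee of about 95 % or more for this substrate.

Step 5
Reactants: 6 (1S,5R)-6,6-dimethyl-3-oxabicyclo[3.1.0]hexan-2-one
Product: 7 (1S,3R)-3-(hydroxymethyl)-N-methoxy-N,2,2-trimethylcyclopropane-1-carboxamide
Conditions: MeNH(OMe)·HCl, i-PrMgCl, THF, −20 to 0 °C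
Reagents that add atoms: N,O-dimethylhydroxylamine hydrochloride, CNOC.Cl
Why: Aminolysis of the lactone by the chloromagnesium amide (Weinreb amide formation) differentiates the two cyclopropane arms without touching the stereocenters.

Step 6
Reactants: 7 (1S,3R)-3-(hydroxymethyl)-N-methoxy-N,2,2-trimethylcyclopropane-1-carboxamide
Product: 8 (1S,3R)-N-methoxy-N,2,2-trimethyl-3-{[(triethylsilyl)oxy]methyl}cyclopropane-1-carboxamide
Conditions: Et3SiCl, imidazole, CH2Cl2, 0 °C
Reagents that add atoms: chlorotriethylsilane, CC[Si](Cl)(CC)CC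
Why: Silylation of the primary alcohol also prevents relactonisation.

Step 7
Reactants: 8 (1S,3R)-N-methoxy-N,2,2-trimethyl-3-{[(triethylsilyl)oxy]methyl}cyclopropane-1-carboxamide
Product: 9 (1S,3R)-2,2-dimethyl-3-{[(triethylsilyl)oxy]methyl}cyclopropane-1-carbaldehyde (fragment 1)
Conditions: i-Bu2AlH, THF, −78 °C; Rochelle salt work-up
Reagents that add atoms: none
Why: Weinreb amide reduction stops at the aldehyde through the chelated tetrahedral intermediate, and the cis aldehyde does not epimerise because a cyclopropyl enolate is not formed at −78 °C.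

**Fragment 2 (steps 8–14)**

Step 8
Reactants: 10 prop-2-yn-1-ol
Product: 11 tert-butyldimethyl(prop-2-yn-1-yloxy)silane
Conditions: t-BuMe2SiCl, imidazole, CH2Cl2, rt
Reagents that add atoms: tert-butylchlorodimethylsilane, CC(C)(C)[Si](C)(C)Cl
Why: Standard silyl protection of the primary alcohol.

Step 9
Reactants: 11 tert-butyldimethyl(prop-2-yn-1-yloxy)silane
Product: 12 (Z)-tert-butyldimethyl{[2-(tributylstannyl)-3-(trimethylsilyl)prop-2-en-1-yl]oxy}silane
Conditions: Me3SiSnBu3, Pd(PPh3)4 (2 mol %), THF, 65 °C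
Reagents that add atoms: tributyl(trimethylsilyl)stannane, CCCC[Sn](CCCC)(CCCC)[Si](C)(C)C
Why: Pd-catalysed syn silylstannation of a terminal alkyne (Si–Sn oxidative addition to zerovalent palladium, syn insertion, reductive elimination) puts tin on the internal and silicon on the terminal carbon, cis to each other.

Step 10
Reactants: 12 (Z)-tert-butyldimethyl{[2-(tributylstannyl)-3-(trimethylsilyl)prop-2-en-1-yl]oxy}silane
Product: 13 (Z)-tert-butyl{[2-iodo-3-(trimethylsilyl)prop-2-en-1-yl]oxy}dimethylsilane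
Conditions: I2, CH2Cl2, 0 °C
Reagents that add atoms: iodine, II
Why: Iododestannylation is ipso and stereoretentive and is far faster at C–Sn than at C–Si, so iodine ends cis to the silyl group.

Step 11
Reactants: 13 (Z)-tert-butyl{[2-iodo-3-(trimethylsilyl)prop-2-en-1-yl]oxy}dimethylsilane; 14 ethynyltrimethylsilane
Product: 15 (E)-tert-butyldimethyl({4-(trimethylsilyl)-2-[(trimethylsilyl)methylidene]but-3-yn-1-yl}oxy)silane
Conditions: PdCl2(PPh3)2 (3 mol %), CuI (5 mol %), i-Pr2NH, THF, rt
Reagents that add atoms: none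
Why: Sonogashira coupling of the alkenyl iodide with retention of geometry forms the C9–C9a bond and leaves the vinylic silyl group cis to the alkyne.

Step 12
Reactants: 15 (E)-tert-butyldimethyl({4-(trimethylsilyl)-2-[(trimethylsilyl)methylidene]but-3-yn-1-yl}oxy)silane
Product: 16 (E)-tert-butyl{[2-(iodomethylidene)-4-(trimethylsilyl)but-3-yn-1-yl]oxy}dimethylsilane
Conditions: N-iodosuccinimide, (CF3)2CHOH, 0 °C
Reagents that add atoms: N-iodosuccinimide, O=C1CCC(=O)N1I
Why: Ipso-iododesilylation of the vinylsilane through the β-silyl cation proceeds with retention, while the alkynylsilane is inert without a silver salt.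

Step 13
Reactants: 16 (E)-tert-butyl{[2-(iodomethylidene)-4-(trimethylsilyl)but-3-yn-1-yl]oxy}dimethylsilane
Product: 17 (E)-tert-butyl{[2-(iodomethylidene)but-3-yn-1-yl]oxy}dimethylsilane
Conditions: K2CO3 (0.2 equiv), MeOH, 0 °C
Reagents that add atoms: none
Why: Methanolysis removes only the alkynyl silyl group (protiodesilylation).

Step 14
Reactants: 17 (E)-tert-butyl{[2-(iodomethylidene)but-3-yn-1-yl]oxy}dimethylsilane; 18 acetic acid
Product: 19 (1Z,3E)-3-{[(tert-butyldimethylsilyl)oxy]methyl}-4-iodobuta-1,3-dien-1-yl acetate (fragment 2)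
Conditions: Ru(2-methylallyl)2(dppb) (2 mol %), toluene, 60 °C
Reagents that add atoms: none
Why: Ru-catalysed anti-Markovnikov addition of a carboxylic acid to a terminal alkyne through a ruthenium vinylidene (Dixneuf-type hydro-oxycarbonylation) gives the (Z)-enol ester, a reaction established for conjugated enynes; the alkenyl iodide is inert to divalent ruthenium.

**Union and completion (steps 15–20)**

Step 15
Reactants: 9 (1S,3R)-2,2-dimethyl-3-{[(triethylsilyl)oxy]methyl}cyclopropane-1-carbaldehyde; 19 (1Z,3E)-3-{[(tert-butyldimethylsilyl)oxy]methyl}-4-iodobuta-1,3-dien-1-yl acetate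
Product: 21 (1Z,3E)-3-{[(tert-butyldimethylsilyl)oxy]methyl}-5-[(1S,3R)-2,2-dimethyl-3-{[(triethylsilyl)oxy]methyl}cyclopropyl]-5-[(triethylsilyl)oxy]penta-1,3-dien-1-yl acetate (C-5 epimers), via chromium alkoxide 20 (not isolated)
Conditions: CrCl2 (20 mol %), NiCl2 (2 mol %), Mn powder, Et3SiCl, DMF/THF, rt
Reagents that add atoms: chlorotriethylsilane, CC[Si](Cl)(CC)CC
Why: Nozaki–Hiyama–Kishi coupling in its chromium-catalytic form: zerovalent nickel inserts into the C–I bond with retention of olefin geometry, transmetalation gives an alkenyl species of trivalent chromium that adds only to the aldehyde (acetate and silyl ethers are inert), Et3SiCl frees chromium from the alkoxide as the silyl ether and Mn regenerates divalent chromium; the new carbinol centre forms unselectively and is oxidised later.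

Step 16
Reactants: 21 (1Z,3E)-3-{[(tert-butyldimethylsilyl)oxy]methyl}-5-[(1S,3R)-2,2-dimethyl-3-{[(triethylsilyl)oxy]methyl}cyclopropyl]-5-[(triethylsilyl)oxy]penta-1,3-dien-1-yl acetate
Product: 22 (1Z,3E)-3-{[(tert-butyldimethylsilyl)oxy]methyl}-5-[(1S,3R)-3-formyl-2,2-dimethylcyclopropyl]-5-[(triethylsilyl)oxy]penta-1,3-dien-1-yl acetate (C-5 epimers)
Conditions: (COCl)2, DMSO, CH2Cl2, −78 to −40 °C; Et3N, −78 to 0 °C
Reagents that add atoms: none
Why: Swern conditions turn a primary triethylsilyl ether directly into the aldehyde (the chlorosulfonium ion displaces silicon at the unhindered oxygen), while the secondary triethylsilyl ether, the tert-butyldimethylsilyl ether and the enol acetate stay; no stereocenter is touched.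

Step 17
Reactants: 22 (1Z,3E)-3-{[(tert-butyldimethylsilyl)oxy]methyl}-5-[(1S,3R)-3-formyl-2,2-dimethylcyclopropyl]-5-[(triethylsilyl)oxy]penta-1,3-dien-1-yl acetate; 23 sodium malondialdehyde
Product: 25 (1S,4aR,5R,6S,9aR)-9-{[(tert-butyldimethylsilyl)oxy]methyl}-4-formyl-5,6-(propane-2,2-diyl)-7-[(triethylsilyl)oxy]-1,4a,5,6,7,9a-hexahydrocyclohepta[c]pyran-1-yl acetate (C-7 epimers), via alkylidene malondialdehyde 24 (not isolated)
Conditions: 23 (1.5 equiv), AcOH (1.5 equiv), ethylenediammonium diacetate (10 mol %), 4 Å MS, CH2Cl2, 0 °C to rt; then Yb(fod)3 (5 mol %), 40 °C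
Reagents that add atoms: none
Why: Proposed new method: a domino Knoevenagel condensation / intramolecular inverse-electron-demand oxa-Diels–Alder reaction in which a (Z)-enol acetate is the 2π partner and a seven-membered carbocycle is closed; the 2-formyl enal 24 is a very electron-poor 1-oxadiene and two-point binding of its formyl oxygens to Yb(fod)3 should lower its LUMO enough for the weakly donating enol ester, while the cis-cyclopropane and the C8=C9 olefin hold C4a and C9a close; the vinylcyclopropane reacts in its s-trans bisected conformer from the face that carries the tether, which puts C4 anti to the CMe2 bridge (sets C4a), and the (Z)-enol acetate reacts with tether and acetoxy group endo, which gives the cis ring fusion and the C1 acetate cis to C9 (sets C9a and C1); the closest known reactions are the Tietze domino Knoevenagel / intramolecular hetero-Diels–Alder reaction with enol ethers and alkenes and lanthanide-catalysed hetero-Diels–Alder reactions of enals with vinyl ethers.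

Step 18
Reactants: 25 (1S,4aR,5R,6S,9aR)-9-{[(tert-butyldimethylsilyl)oxy]methyl}-4-formyl-5,6-(propane-2,2-diyl)-7-[(triethylsilyl)oxy]-1,4a,5,6,7,9a-hexahydrocyclohepta[c]pyran-1-yl acetate
Product: 27 (1S,4aR,5R,6S,9aR)-4-(acetoxymethyl)-9-{[(tert-butyldimethylsilyl)oxy]methyl}-5,6-(propane-2,2-diyl)-7-[(triethylsilyl)oxy]-1,4a,5,6,7,9a-hexahydrocyclohepta[c]pyran-1-yl acetate (C-7 epimers), via allylic alcohol 26 (not isolated)
Conditions: NaBH4, CeCl3·7H2O, MeOH/CH2Cl2, −40 °C; concentrate; Ac2O, pyridine, DMAP (cat.), CH2Cl2, 0 °C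
Reagents that add atoms: acetic anhydride, CC(=O)OC(C)=O
Why: Luche 1,2-reduction of the vinylogous formate and in-flask acetylation of the acid-sensitive allylic alcohol; the short, cold hydride exposure should spare the acetal acetate.

Step 19
Reactants: 27 (1S,4aR,5R,6S,9aR)-4-(acetoxymethyl)-9-{[(tert-butyldimethylsilyl)oxy]methyl}-5,6-(propane-2,2-diyl)-7-[(triethylsilyl)oxy]-1,4a,5,6,7,9a-hexahydrocyclohepta[c]pyran-1-yl acetate
Product: 28 (1S,4aR,5R,6S,9aR)-4-(acetoxymethyl)-7-hydroxy-9-(hydroxymethyl)-5,6-(propane-2,2-diyl)-1,4a,5,6,7,9a-hexahydrocyclohepta[c]pyran-1-yl acetate (C-7 epimers)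
Conditions: HF·pyridine, pyridine, THF, 0 °C to rt
Reagents that add atoms: none
Why: Buffered fluoride desilylation removes both silyl ethers and leaves the two acetates and the enol ether.

Step 20
Reactants: 28 (1S,4aR,5R,6S,9aR)-4-(acetoxymethyl)-7-hydroxy-9-(hydroxymethyl)-5,6-(propane-2,2-diyl)-1,4a,5,6,7,9a-hexahydrocyclohepta[c]pyran-1-yl acetate
Product: 29 (1S,4aR,5R,6S,9aR)-4-(acetoxymethyl)-9-formyl-7-oxo-5,6-(propane-2,2-diyl)-1,4a,5,6,7,9a-hexahydrocyclohepta[c]pyran-1-yl acetate (target)
Conditions: Dess–Martin periodinane (2.5 equiv), NaHCO3, CH2Cl2, 0 °C to rt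
Reagents that add atoms: none
Why: Dess–Martin oxidation of the secondary and the primary allylic alcohol gives the enone and the enal in one operation and erases the undefined C7 centre; the buffer protects the acetal acetate and the C9a hydrogen.

## Compound list

1 | 3-methylbut-2-en-1-ol (prenol) | CC(C)=CCO | starting material
2 | diketene (4-methylideneoxetan-2-one) | C=C1CC(=O)O1 | starting material
3 | 3-methylbut-2-en-1-yl 3-oxobutanoate | CC(C)=CCOC(=O)CC(C)=O | intermediate
4 | 3-methylbut-2-en-1-yl 2-diazo-3-oxobutanoate | CC(C)=CCOC(=O)C(=[N+]=[N-])C(C)=O | intermediate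
5 | 3-methylbut-2-en-1-yl diazoacetate | CC(C)=CCOC(=O)C=[N+]=[N-] | intermediate
6 | (1S,5R)-6,6-dimethyl-3-oxabicyclo[3.1.0]hexan-2-one | O=C1[C@H]2[C@@H](CO1)C2(C)C | intermediate
7 | (1S,3R)-3-(hydroxymethyl)-N-methoxy-N,2,2-trimethylcyclopropane-1-carboxamide (cis) | CON(C)C(=O)[C@H]1[C@@H](CO)C1(C)C | intermediate
8 | (1S,3R)-N-methoxy-N,2,2-trimethyl-3-{[(triethylsilyl)oxy]methyl}cyclopropane-1-carboxamide | CON(C)C(=O)[C@H]1[C@@H](CO[Si](CC)(CC)CC)C1(C)C | intermediate
9 | (1S,3R)-2,2-dimethyl-3-{[(triethylsilyl)oxy]methyl}cyclopropane-1-carbaldehyde (fragment 1, cis) | O=C[C@H]1[C@@H](CO[Si](CC)(CC)CC)C1(C)C | intermediate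
10 | prop-2-yn-1-ol | C#CCO | starting material
11 | tert-butyldimethyl(prop-2-yn-1-yloxy)silane | C#CCO[Si](C)(C)C(C)(C)C | intermediate
12 | (Z)-tert-butyldimethyl{[2-(tributylstannyl)-3-(trimethylsilyl)prop-2-en-1-yl]oxy}silane (Si and Sn cis) | C[Si](C)(C)/C=C(\[Sn](CCCC)(CCCC)CCCC)CO[Si](C)(C)C(C)(C)C | intermediate
13 | (Z)-tert-butyl{[2-iodo-3-(trimethylsilyl)prop-2-en-1-yl]oxy}dimethylsilane (I and Si cis) | C[Si](C)(C)/C=C(\I)CO[Si](C)(C)C(C)(C)C | intermediate
14 | ethynyltrimethylsilane | C#C[Si](C)(C)C | starting material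
15 | (E)-tert-butyldimethyl({4-(trimethylsilyl)-2-[(trimethylsilyl)methylidene]but-3-yn-1-yl}oxy)silane (vinylic Si cis to the alkyne) | C[Si](C)(C)/C=C(\C#C[Si](C)(C)C)CO[Si](C)(C)C(C)(C)C | intermediate
16 | (E)-tert-butyl{[2-(iodomethylidene)-4-(trimethylsilyl)but-3-yn-1-yl]oxy}dimethylsilane (I cis to the alkyne) | I/C=C(\C#C[Si](C)(C)C)CO[Si](C)(C)C(C)(C)C | intermediate
17 | (E)-tert-butyl{[2-(iodomethylidene)but-3-yn-1-yl]oxy}dimethylsilane | I/C=C(\C#C)CO[Si](C)(C)C(C)(C)C | intermediate
18 | acetic acid | CC(=O)O | starting material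
19 | (1Z,3E)-3-{[(tert-butyldimethylsilyl)oxy]methyl}-4-iodobuta-1,3-dien-1-yl acetate (fragment 2; I cis to the acetoxyvinyl group) | CC(=O)O/C=C\C(CO[Si](C)(C)C(C)(C)C)=C/I | intermediate
20 | dichlorochromium alkoxide (trivalent chromium) of the coupled allylic alcohol, C-7 epimers | CC(=O)O/C=C\C(CO[Si](C)(C)C(C)(C)C)=C/C(O[Cr](Cl)Cl)[C@H]1[C@@H](CO[Si](CC)(CC)CC)C1(C)C | intermediate
21 | (1Z,3E)-3-{[(tert-butyldimethylsilyl)oxy]methyl}-5-[(1S,3R)-2,2-dimethyl-3-{[(triethylsilyl)oxy]methyl}cyclopropyl]-5-[(triethylsilyl)oxy]penta-1,3-dien-1-yl acetate (C-5 epimers) | CC(=O)O/C=C\C(CO[Si](C)(C)C(C)(C)C)=C/C(O[Si](CC)(CC)CC)[C@H]1[C@@H](CO[Si](CC)(CC)CC)C1(C)C | intermediate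
22 | (1Z,3E)-3-{[(tert-butyldimethylsilyl)oxy]methyl}-5-[(1S,3R)-3-formyl-2,2-dimethylcyclopropyl]-5-[(triethylsilyl)oxy]penta-1,3-dien-1-yl acetate (C-5 epimers) | CC(=O)O/C=C\C(CO[Si](C)(C)C(C)(C)C)=C/C(O[Si](CC)(CC)CC)[C@H]1[C@@H](C=O)C1(C)C | intermediate
23 | sodium malondialdehyde (sodium 3-oxoprop-1-en-1-olate) | [Na+].[O-]/C=C/C=O | starting material
24 | alkylidene malondialdehyde: 22 with the cyclopropane formyl group replaced by a 2-formyl-3-oxoprop-1-en-1-yl group, cyclopropane configuration unchanged | CC(=O)O/C=C\C(CO[Si](C)(C)C(C)(C)C)=C/C(O[Si](CC)(CC)CC)[C@H]1[C@@H](C=C(C=O)C=O)C1(C)C | intermediate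
25 | (1S,4aR,5R,6S,9aR)-9-{[(tert-butyldimethylsilyl)oxy]methyl}-4-formyl-5,6-(propane-2,2-diyl)-7-[(triethylsilyl)oxy]-1,4a,5,6,7,9a-hexahydrocyclohepta[c]pyran-1-yl acetate (H-1, H-4a, H-9a and the CMe2 bridge on one face; C-7 epimers) | O=CC1=CO[C@@H](OC(C)=O)[C@H]2C(CO[Si](C)(C)C(C)(C)C)=CC(O[Si](CC)(CC)CC)[C@H]3[C@@H]([C@@H]12)C3(C)C | intermediate
26 | 4-(hydroxymethyl) analogue of 25 | OCC1=CO[C@@H](OC(C)=O)[C@H]2C(CO[Si](C)(C)C(C)(C)C)=CC(O[Si](CC)(CC)CC)[C@H]3[C@@H]([C@@H]12)C3(C)C | intermediate
27 | (1S,4aR,5R,6S,9aR)-4-(acetoxymethyl)-9-{[(tert-butyldimethylsilyl)oxy]methyl}-5,6-(propane-2,2-diyl)-7-[(triethylsilyl)oxy]-1,4a,5,6,7,9a-hexahydrocyclohepta[c]pyran-1-yl acetate (C-7 epimers) | CC(=O)OCC1=CO[C@@H](OC(C)=O)[C@H]2C(CO[Si](C)(C)C(C)(C)C)=CC(O[Si](CC)(CC)CC)[C@H]3[C@@H]([C@@H]12)C3(C)C | intermediate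
28 | (1S,4aR,5R,6S,9aR)-4-(acetoxymethyl)-7-hydroxy-9-(hydroxymethyl)-5,6-(propane-2,2-diyl)-1,4a,5,6,7,9a-hexahydrocyclohepta[c]pyran-1-yl acetate (C-7 epimers) | CC(=O)OCC1=CO[C@@H](OC(C)=O)[C@H]2C(CO)=CC(O)[C@H]3[C@@H]([C@@H]12)C3(C)C | intermediate
29 | (1S,4aR,5R,6S,9aR)-4-(acetoxymethyl)-9-formyl-7-oxo-5,6-(propane-2,2-diyl)-1,4a,5,6,7,9a-hexahydrocyclohepta[c]pyran-1-yl acetate (CNP0263020.2) | CC(=O)OCC1=CO[C@@H](OC(C)=O)[C@H]2C(C=O)=CC(=O)[C@H]3[C@@H]([C@@H]12)C3(C)C | target

## Step count and risks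

Total step count: 20. Longest linear sequence: 13 steps (steps 1–7 or steps 8–14, followed by steps 15–20), which is 65 % of the total.

The three steps most likely to fail:

**Step 17 (the proposed new cycloaddition).** The enol acetate may be too weak a dienophile, or the ring fusion may come out trans.

**Step 15 (fragment coupling).** The hindered cis-cyclopropane aldehyde and the sensitive iododienyl acetate may couple poorly under nickel/chromium catalysis. The fallback replaces the catalytic coupling by a polar organolithium addition and moves the enol ester formation behind the union. It sets out from 9 and 16 and comes back at 21. Iodine–lithium exchange on 16 (t-BuLi, Et2O, −78 °C), addition of the alkenyllithium to 9 and in-flask silylation with Et3SiCl give the silylated enyne F1. K2CO3 in MeOH gives the terminal enyne F2, and the ruthenium-catalysed addition of 18 under the conditions of step 14 gives 21.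

**Step 16 (oxidative desilylation).** Discrimination between the two triethylsilyl ethers, or survival of the dienyl acetate under activated DMSO, may fail. The fallback separates unmasking and oxidation; it sets out from 21 and comes back at 22. Selective methanolysis of the primary silyl ether (pyridinium p-toluenesulfonate, MeOH/CH2Cl2, −20 °C) gives the primary alcohol F3, which TEMPO (cat.) with PhI(OAc)2 oxidises to 22 without touching the secondary silyl ether.

Further compounds
F1 | step 15 | (E)-configured C8=C9 enyne with trimethylsilyl on the alkyne: 5-[(1S,3R)-cyclopropyl] bis(triethylsilyl) ether, C7 cis to the alkyne, C-7 epimers | C[Si](C)(C)C#C\C(CO[Si](C)(C)C(C)(C)C)=C/C(O[Si](CC)(CC)CC)[C@H]1[C@@H](CO[Si](CC)(CC)CC)C1(C)C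
F2 | step 15 | terminal alkyne obtained from F1 by loss of the alkynyl trimethylsilyl group | C#C\C(CO[Si](C)(C)C(C)(C)C)=C/C(O[Si](CC)(CC)CC)[C@H]1[C@@H](CO[Si](CC)(CC)CC)C1(C)C
F3 | step 16 | primary alcohol obtained from 21 by loss of the primary triethylsilyl group | CC(=O)O/C=C\C(CO[Si](C)(C)C(C)(C)C)=C/C(O[Si](CC)(CC)CC)[C@H]1[C@@H](CO)C1(C)C
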